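**Retrosynthetic overview**

1. Target 19 ← global desilylation of 18 ← ring-enlarging 1,2-shift of the fused α-hydroxy ketone 15, a cis-bicyclo[3.3.0]octenone whose stereocentres are easier to set than those of the bridged target.
2. 15 ← Luche reduction and enolate hydroxylation ← bicyclic β-diketone 13 ← Nazarov cyclization of dienone 12 ← carbonylative Stille coupling of iodoenone 10.
3. Enone 9 (ring B with the aryl and methyl centres) ← allyl conjugate addition/Saegusa–Ito oxidation, methyl cuprate addition/elimination and Suzuki coupling on the chiral-pool enone 3.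
4. Ring order: ring B (cyclopentenone from 3) first; five-membered ring A annulated by the Nazarov step; ring A then enlarged to the six-membered ring while ring B becomes the five-membered ring carrying the ketone bridge.
5. Enabling feature: in 15 the ring-fusion carbinol carbon C8 (tertiary OH) lies between the ring B ketone carbon C5 and carbon C4 of the five-membered ring A (C1, C2, C3, C4, C8); once C5 is an oxocarbenium ion, the ring bond C8–C4 can migrate to C5 and C8 becomes the ketone.

Key step: step 11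

Remarks. Atom labels C1–C8 in the text are always those of the target frame (C1 allyl bridgehead, C2=C3(OMe), C4 carbinol, C5 methoxy bridgehead, C6 aryl, C7 methyl, C8 ketone). Ar = 4-(tert-butyldimethylsilyloxy)-3-methoxyphenyl. Assumption: 1, 3 and stannane 11 are taken as purchasable (11 is otherwise one step from methyl vinyl ether, t-BuLi and Bu3SnCl).

**Route**

Step 1
Reactants: 1 2-methoxy-4-(4,4,5,5-tetramethyl-1,3,2-dioxaborolan-2-yl)phenol
Product: 2 tert-butyl[2-methoxy-4-(4,4,5,5-tetramethyl-1,3,2-dioxaborolan-2-yl)phenoxy]dimethylsilane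
Conditions: TBSCl, imidazole, DMF, rt
Reagents that add atoms: tert-butyldimethylsilyl chloride, CC(C)(C)[Si](C)(C)Cl
Why: Imidazole-promoted O-silylation of the phenol masks the acidic OH against the organometallic steps that follow; no stereocentre is involved.

Step 2
Reactants: 3 (R)-4-[(tert-butyldimethylsilyl)oxy]cyclopent-2-en-1-one
Product: 4 (R)-4-[(tert-butyldimethylsilyl)oxy]-2-iodocyclopent-2-en-1-one
Conditions: I2, pyridine, CH2Cl2, 0 °C to rt
Reagents that add atoms: iodine, II
Why: α-Iodination of the enone by pyridine conjugate addition, iodination of the enolate and elimination should proceed without touching the silyloxy stereocentre.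

Step 3
Reactants: 4 (R)-4-[(tert-butyldimethylsilyl)oxy]-2-iodocyclopent-2-en-1-one; 2 tert-butyl[2-methoxy-4-(4,4,5,5-tetramethyl-1,3,2-dioxaborolan-2-yl)phenoxy]dimethylsilane
Product: 5 (R)-2-Ar-4-[(tert-butyldimethylsilyl)oxy]cyclopent-2-en-1-one
Conditions: PdCl2(PhCN)2 (cat.), AsPh3, Ag2O, THF–H2O, rt
Reagents that add atoms: none
Why: Suzuki–Miyaura coupling of the α-iodoenone under silver oxide activation at room temperature should install the aryl group without β-elimination of the silyloxy group.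

Step 4
Reactants: 5 (R)-2-Ar-4-[(tert-butyldimethylsilyl)oxy]cyclopent-2-en-1-one
Product: 7 (4S,5S)-5-Ar-4-methylcyclopent-2-en-1-one, via silyloxy ketone 6 (not isolated)
Conditions: Me2CuLi, Et2O, −78 °C; NH4Cl quench; then DBU, CH2Cl2, 0 °C, short contact
Reagents that add atoms: lithium dimethylcuprate, [Li+].C[Cu-]C
Why: Gilman cuprate conjugate addition anti to the silyloxy group sets the methyl-bearing centre (C7), E1cB loss of silanol from 6 gives the transposed enone, and the enolizable aryl-bearing carbon (C6) should settle trans to the methyl group.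

Step 5
Reactants: 7 (4S,5S)-5-Ar-4-methylcyclopent-2-en-1-one
Product: 9 (4R,5S)-3-allyl-5-Ar-4-methylcyclopent-2-en-1-one, via silyl enol ether 8 (not isolated)
Conditions: CH2=CHCH2MgBr, CuBr·SMe2 (cat.), Me3SiCl, THF, −78 °C; then Pd(OAc)2, MeCN, rt
Reagents that add atoms: allylmagnesium bromide, C=CC[Mg]Br; chlorotrimethylsilane, C[Si](C)(C)Cl (silyl group only in 8)
Why: Copper-catalysed conjugate allylation with silyl trapping gives the regiodefined enol ether 8, and Saegusa–Ito oxidation should return the enone on the same side, so the transient allyl-bearing centre becomes sp2 again.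

Step 6
Reactants: 9 (4R,5S)-3-allyl-5-Ar-4-methylcyclopent-2-en-1-one
Product: 10 (4R,5S)-3-allyl-5-Ar-2-iodo-4-methylcyclopent-2-en-1-one
Conditions: I2, pyridine, CH2Cl2, rt
Reagents that add atoms: iodine, II
Why: The same α-iodination of an enone as in step 2 should place the halogen on C8 for the coupling; the existing stereocentres are not involved.

Step 7
Reactants: 10 (4R,5S)-3-allyl-5-Ar-2-iodo-4-methylcyclopent-2-en-1-one; 11 tributyl(1-methoxyvinyl)stannane
Product: 12 (4R,5S)-3-allyl-5-Ar-2-(2-methoxyacryloyl)-4-methylcyclopent-2-en-1-one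
Conditions: Pd2(dba)3 (cat.), AsPh3, LiCl, CO (1 atm), NMP, 50 °C
Reagents that add atoms: carbon monoxide, [C-]#[O+]
Why: Carbonylative Stille coupling (oxidative addition, CO insertion, transmetalation with the vinylstannane) should give the cross-conjugated dienone needed for the electrocyclization.

Step 8
Reactants: 12 (4R,5S)-3-allyl-5-Ar-2-(2-methoxyacryloyl)-4-methylcyclopent-2-en-1-one
Product: 13 (1S,5R,6R,7S)-5-allyl-7-Ar-3-methoxy-6-methylbicyclo[3.3.0]oct-3-ene-2,8-dione
Conditions: Cu(OTf)2 (10 mol %), ClCH2CH2Cl, rt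
Reagents that add atoms: none
Why: Polarized Nazarov cyclization (donor 2-methoxyvinyl terminus C2, acceptor alkylidene β-diketone terminus C1) should close ring A by conrotatory 4π electrocyclization, C2 bonding to C1 on the face anti to the adjacent methyl group, which sets the quaternary centre C1 with allyl cis to methyl; proton loss from C2 gives the α-methoxy enone.

Step 9
Reactants: 13 (1S,5R,6R,7S)-5-allyl-7-Ar-3-methoxy-6-methylbicyclo[3.3.0]oct-3-ene-2,8-dione
Product: 14 (1R,5R,6R,7S)-5-allyl-7-Ar-1-hydroxy-3-methoxy-6-methylbicyclo[3.3.0]oct-3-ene-2,8-dione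
Conditions: KN(SiMe3)2, THF, −78 °C; 2-(phenylsulfonyl)-3-phenyloxaziridine; NH4Cl quench
Reagents that add atoms: 2-(phenylsulfonyl)-3-phenyloxaziridine, O=S(=O)(c1ccccc1)N1OC1c1ccccc1
Why: Davis oxidation of the β-diketone enolate should hydroxylate the ring-fusion carbon C8 only, the oxygen entering cis to the angular allyl group because only the cis-fused bicyclo[3.3.0] frame is attainable.

Step 10
Reactants: 14 (1R,5R,6R,7S)-5-allyl-7-Ar-1-hydroxy-3-methoxy-6-methylbicyclo[3.3.0]oct-3-ene-2,8-dione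
Product: 15 (1S,2R,5R,6R,7S)-5-allyl-7-Ar-1,2-dihydroxy-3-methoxy-6-methylbicyclo[3.3.0]oct-3-en-8-one
Conditions: NaBH4, CeCl3·7H2O, MeOH, −78 °C
Reagents that add atoms: none
Why: Luche 1,2-reduction should take the less hindered α-methoxy enone carbonyl (C4) in preference to the C5 ketone flanked by the quaternary C8 and the aryl-bearing C6, hydride arriving on the convex face next to the C8 hydroxyl so that the new C4 hydroxyl is endo and trans to it.

Step 11
Reactants: 15 (1S,2R,5R,6R,7S)-5-allyl-7-Ar-1,2-dihydroxy-3-methoxy-6-methylbicyclo[3.3.0]oct-3-en-8-one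
Product: 18 (1R,4S,5R,6S,7R)-1-allyl-6-Ar-3,5-dimethoxy-7-methyl-4-(trimethylsilyloxy)bicyclo[3.2.1]oct-2-en-8-one, via bis-silyl ether 16 (not isolated), via mixed ketal 17 (not isolated)
Conditions: MeC(OSiMe3)=NSiMe3 (BSA), CH2Cl2, rt; then MeOSiMe3, Me3SiOTf (0.2 equiv), CH2Cl2, −78 to −30 °C; Et3N quench
Reagents that add atoms: N,O-bis(trimethylsilyl)acetamide, CC(=N[Si](C)(C)C)O[Si](C)(C)C; methoxytrimethylsilane, CO[Si](C)(C)C
Why: Proposed new method: after silylation, Me3SiOTf/MeOSiMe3 should turn the single ketone (C5) into mixed ketal 17 and then into a methoxy-oxocarbenium ion whose vacant orbital is parallel to the ring A bond C8–C4, so that C4 shifts from C8 to C5 while the silyloxy group on C8 collapses to the ketone (semipinacol 1,2-shift, driven by exchange of an oxocarbenium ion for a carbonyl group). The closest known reaction types are the Lewis acid semipinacol rearrangement of α-hydroxy ketals and the acid-induced ring enlargement of 1-(1-alkoxyvinyl)cycloalkanols through oxocarbenium ions; new here is that the ion is generated from the ketone under silyl triflate ketalisation conditions and that a fused bicyclo[3.3.0] frame is converted into a bridged one. No ring is closed by a new cyclisation: the five-membered ring A (C1, C2, C3, C4, C8) is enlarged by insertion of C5 to the six-membered ring C1–C2–C3–C4–C5–C8, and ring B thereby becomes the cyclopentanone that carries the C8 bridge. The new stereocentre C5 is fixed by the cis ring fusion, because C4 can reach C5 only on the face of ring B that ring A already occupies, which places OMe exo; C4 migrates with retention, so the endo carbinol of 15 becomes the C4 configuration of the target. The step needs C4 and not C1 to migrate and needs ionisation without loss of the benzylic C6 proton: a C1 shift would contract ring B to a cyclobutane, the oxygen-bearing allylic C4 is the better migrating group, and the absence of amine base at low temperature should suppress enol ether formation.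

Step 12
Reactants: 18 (1R,4S,5R,6S,7R)-1-allyl-6-Ar-3,5-dimethoxy-7-methyl-4-(trimethylsilyloxy)bicyclo[3.2.1]oct-2-en-8-one
Product: 19 (1R,4S,5R,6S,7R)-1-allyl-4-hydroxy-6-(4-hydroxy-3-methoxyphenyl)-3,5-dimethoxy-7-methylbicyclo[3.2.1]oct-2-en-8-one
Conditions: Bu4NF, AcOH, THF, 0 °C
Reagents that add atoms: none
Why: Buffered fluoride desilylation should free the phenol and the C4 carbinol without acid (which would attack the enol ether) and without enough base for retro-aldol cleavage of the β-hydroxy ketone.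

**Compound list**

1 | 2-methoxy-4-(4,4,5,5-tetramethyl-1,3,2-dioxaborolan-2-yl)phenol | COc1cc(B2OC(C)(C)C(C)(C)O2)ccc1O | starting material
2 | tert-butyl[2-methoxy-4-(4,4,5,5-tetramethyl-1,3,2-dioxaborolan-2-yl)phenoxy]dimethylsilane | COc1cc(B2OC(C)(C)C(C)(C)O2)ccc1O[Si](C)(C)C(C)(C)C | intermediate
3 | (R)-4-[(tert-butyldimethylsilyl)oxy]cyclopent-2-en-1-one | O=C1C=C[C@H](O[Si](C)(C)C(C)(C)C)C1 | starting material
4 | (R)-4-[(tert-butyldimethylsilyl)oxy]-2-iodocyclopent-2-en-1-one | O=C1C(I)=C[C@H](O[Si](C)(C)C(C)(C)C)C1 | intermediate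
5 | (R)-2-Ar-4-[(tert-butyldimethylsilyl)oxy]cyclopent-2-en-1-one | O=C1C(c2ccc(O[Si](C)(C)C(C)(C)C)c(OC)c2)=C[C@H](O[Si](C)(C)C(C)(C)C)C1 | intermediate
6 | (2S,3R,4R)-2-Ar-4-[(tert-butyldimethylsilyl)oxy]-3-methylcyclopentan-1-one | O=C1[C@H](c2ccc(O[Si](C)(C)C(C)(C)C)c(OC)c2)[C@@H](C)[C@H](O[Si](C)(C)C(C)(C)C)C1 | intermediate
7 | (4S,5S)-5-Ar-4-methylcyclopent-2-en-1-one | O=C1C=C[C@H](C)[C@H]1c1ccc(O[Si](C)(C)C(C)(C)C)c(OC)c1 | intermediate
8 | {[(3S,4S,5S)-3-allyl-5-Ar-4-methylcyclopent-1-en-1-yl]oxy}trimethylsilane | C[Si](C)(C)OC1=C[C@@H](CC=C)[C@H](C)[C@H]1c1ccc(O[Si](C)(C)C(C)(C)C)c(OC)c1 | intermediate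
9 | (4R,5S)-3-allyl-5-Ar-4-methylcyclopent-2-en-1-one | O=C1C=C(CC=C)[C@H](C)[C@H]1c1ccc(O[Si](C)(C)C(C)(C)C)c(OC)c1 | intermediate
10 | (4R,5S)-3-allyl-5-Ar-2-iodo-4-methylcyclopent-2-en-1-one | O=C1C(I)=C(CC=C)[C@H](C)[C@H]1c1ccc(O[Si](C)(C)C(C)(C)C)c(OC)c1 | intermediate
11 | tributyl(1-methoxyvinyl)stannane | C=C(OC)[Sn](CCCC)(CCCC)CCCC | starting material
12 | (4R,5S)-3-allyl-5-Ar-2-(2-methoxyacryloyl)-4-methylcyclopent-2-en-1-one | O=C1C(C(=O)C(OC)=C)=C(CC=C)[C@H](C)[C@H]1c1ccc(O[Si](C)(C)C(C)(C)C)c(OC)c1 | intermediate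
13 | (1S,5R,6R,7S)-5-allyl-7-Ar-3-methoxy-6-methylbicyclo[3.3.0]oct-3-ene-2,8-dione (cis-fused) | C=CC[C@@]12C=C(OC)C(=O)[C@@H]1C(=O)[C@H](c3ccc(O[Si](C)(C)C(C)(C)C)c(OC)c3)[C@H]2C | intermediate
14 | (1R,5R,6R,7S)-5-allyl-7-Ar-1-hydroxy-3-methoxy-6-methylbicyclo[3.3.0]oct-3-ene-2,8-dione | C=CC[C@@]12C=C(OC)C(=O)[C@]1(O)C(=O)[C@H](c3ccc(O[Si](C)(C)C(C)(C)C)c(OC)c3)[C@H]2C | intermediate
15 | (1S,2R,5R,6R,7S)-5-allyl-7-Ar-1,2-dihydroxy-3-methoxy-6-methylbicyclo[3.3.0]oct-3-en-8-one (trans diol, 2-OH endo) | C=CC[C@@]12C=C(OC)[C@H](O)[C@]1(O)C(=O)[C@H](c3ccc(O[Si](C)(C)C(C)(C)C)c(OC)c3)[C@H]2C | intermediate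
16 | bis(trimethylsilyl) ether of 15 (both hydroxyls silylated; configuration as in 15) | C=CC[C@@]12C=C(OC)[C@H](O[Si](C)(C)C)[C@]1(O[Si](C)(C)C)C(=O)[C@H](c3ccc(O[Si](C)(C)C(C)(C)C)c(OC)c3)[C@H]2C | intermediate
17 | methyl trimethylsilyl mixed ketal of 16 at the ketone carbon (ketal carbon configuration not defined) | C=CC[C@@]12C=C(OC)[C@H](O[Si](C)(C)C)[C@]1(O[Si](C)(C)C)C(OC)(O[Si](C)(C)C)[C@H](c3ccc(O[Si](C)(C)C(C)(C)C)c(OC)c3)[C@H]2C | intermediate
18 | (1R,4S,5R,6S,7R)-1-allyl-6-Ar-3,5-dimethoxy-7-methyl-4-(trimethylsilyloxy)bicyclo[3.2.1]oct-2-en-8-one | C=CC[C@@]12C=C(OC)[C@H](O[Si](C)(C)C)[C@@](OC)(C1=O)[C@H](c3ccc(O[Si](C)(C)C(C)(C)C)c(OC)c3)[C@H]2C | intermediate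
19 | (1R,4S,5R,6S,7R)-1-allyl-4-hydroxy-6-(4-hydroxy-3-methoxyphenyl)-3,5-dimethoxy-7-methylbicyclo[3.2.1]oct-2-en-8-one (6-endo aryl, 7-exo methyl) | C=CC[C@@]12C=C(OC)[C@H](O)[C@@](OC)(C1=O)[C@H](c1ccc(O)c(OC)c1)[C@H]2C | target

**Step count and risks**

Total step count: 12. Longest linear sequence: 11 steps (steps 2 to 12, from 3).

Steps most likely to fail:

1. Step 11 (Proposed new method). The hindered ketone may not ionise, the oxocarbenium ion may lose the benzylic C6 proton to give an aryl-conjugated enol ether, or the shift may become dissociative (retro-aldol-type cleavage and re-closure) and erode the C4 configuration. Fallback with known chemistry, setting out from 15: selective silylation of the secondary C4 hydroxyl (TBSOTf, 2,6-lutidine, −78 °C) should give the mono-silyl ether F1. The classical α-ketol (acyloin) rearrangement under aluminium alkoxide catalysis (Al(OtBu)3, toluene, 80 °C) should then move C4 from C8 to the C5 carbonyl carbon and give the bridgehead alcohol F2. O-Methylation with Me3OBF4 and 1,8-bis(dimethylamino)naphthalene should give the methyl ether F3, and Bu4NF/AcOH removes both silyl groups, so the route comes back at 19.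

2. Step 10. Chemoselectivity between the two ketones may be poor, with competing reduction at C5. Fallback, setting out from 14: Me3SiOTf/Et3N should convert the enolizable C5 ketone into its aryl-conjugated silyl enol ether and silylate the tertiary hydroxyl, giving the bis-silyl dienone F4, in which only the non-enolizable C4 carbonyl remains. NaBH4/CeCl3 should then give the allylic alcohol F5 with the same convex-face selectivity. K2CO3 in MeOH at 0 °C removes both trimethylsilyl groups, C6 re-equilibrating to the trans arrangement, and the route comes back at 15.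

3. Step 7. Carbonyl insertion at the hindered tetrasubstituted alkenylpalladium may be slow, so that direct coupling or loss of iodine competes. Fallback, setting out from 7: α-iodination (I2, pyridine) of the unsubstituted enone should give the iodoenone F6, and carbonylative Stille coupling with 11 on this unhindered iodide the acyl enone F7. Copper-catalysed conjugate addition of allylmagnesium bromide to this doubly activated acceptor should give the β-diketone F8. Selenenylation (PhSeCl, pyridine) should give the selenide F9, and H2O2 oxidation with selenoxide syn-elimination restores the ring double bond, so the route comes back at 12.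

**Further compounds**

F1 | step 11 | (1S,2R,5R,6R,7S)-5-allyl-7-Ar-2-(tert-butyldimethylsilyloxy)-1-hydroxy-3-methoxy-6-methylbicyclo[3.3.0]oct-3-en-8-one | C=CC[C@@]12C=C(OC)[C@H](O[Si](C)(C)C(C)(C)C)[C@]1(O)C(=O)[C@H](c3ccc(O[Si](C)(C)C(C)(C)C)c(OC)c3)[C@H]2C
F2 | step 11 | (1R,4R,5R,6S,7R)-1-allyl-6-Ar-4-(tert-butyldimethylsilyloxy)-5-hydroxy-3-methoxy-7-methylbicyclo[3.2.1]oct-2-en-8-one | C=CC[C@@]12C=C(OC)[C@H](O[Si](C)(C)C(C)(C)C)[C@@](O)(C1=O)[C@H](c3ccc(O[Si](C)(C)C(C)(C)C)c(OC)c3)[C@H]2C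
F3 | step 11 | (1R,4S,5R,6S,7R)-1-allyl-6-Ar-4-(tert-butyldimethylsilyloxy)-3,5-dimethoxy-7-methylbicyclo[3.2.1]oct-2-en-8-one | C=CC[C@@]12C=C(OC)[C@H](O[Si](C)(C)C(C)(C)C)[C@@](OC)(C1=O)[C@H](c3ccc(O[Si](C)(C)C(C)(C)C)c(OC)c3)[C@H]2C
F4 | step 10 | (1R,5R,6S)-5-allyl-7-Ar-3-methoxy-6-methyl-1,8-bis(trimethylsilyloxy)bicyclo[3.3.0]octa-3,7-dien-2-one | C=CC[C@@]12C=C(OC)C(=O)[C@]1(O[Si](C)(C)C)C(O[Si](C)(C)C)=C(c3ccc(O[Si](C)(C)C(C)(C)C)c(OC)c3)[C@H]2C
F5 | step 10 | (1S,2S,5R,6S)-5-allyl-7-Ar-3-methoxy-6-methyl-1,8-bis(trimethylsilyloxy)bicyclo[3.3.0]octa-3,7-dien-2-ol (2-OH endo) | C=CC[C@@]12C=C(OC)[C@H](O)[C@]1(O[Si](C)(C)C)C(O[Si](C)(C)C)=C(c3ccc(O[Si](C)(C)C(C)(C)C)c(OC)c3)[C@H]2C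
F6 | step 7 | (4R,5S)-5-Ar-2-iodo-4-methylcyclopent-2-en-1-one | O=C1C(I)=C[C@H](C)[C@H]1c1ccc(O[Si](C)(C)C(C)(C)C)c(OC)c1
F7 | step 7 | (4S,5S)-5-Ar-2-(2-methoxyacryloyl)-4-methylcyclopent-2-en-1-one | O=C1C(C(=O)C(OC)=C)=C[C@H](C)[C@H]1c1ccc(O[Si](C)(C)C(C)(C)C)c(OC)c1
F8 | step 7 | (3S,4S,5S)-3-allyl-5-Ar-2-(2-methoxyacryloyl)-4-methylcyclopentan-1-one (C2 not defined, enolizable) | O=C1C(C(=O)C(OC)=C)[C@@H](CC=C)[C@H](C)[C@H]1c1ccc(O[Si](C)(C)C(C)(C)C)c(OC)c1
F9 | step 7 | (3S,4R,5S)-3-allyl-5-Ar-2-(2-methoxyacryloyl)-4-methyl-2-(phenylselanyl)cyclopentan-1-one (C2 not defined) | O=C1C([Se]c2ccccc2)(C(=O)C(OC)=C)[C@@H](CC=C)[C@H](C)[C@H]1c1ccc(O[Si](C)(C)C(C)(C)C)c(OC)c1
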